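Ring C is disconnected at O1–C2 and C4–C4a, which returns the flavanone to a silyl-protected caffeate ester of 2,4-diprenylphloroglucinol. In the key step a photo-Fries acyl shift moves the cinnamoyl group from oxygen to C4a, the only unsubstituted carbon of ring A, and a cinchona-derived thiourea then closes the resulting chalcone by 6-endo oxa-Michael addition, setting C2 as S. The step exploits the local mirror symmetry of ring A about the C4a–C7 axis: O1 and the 5-hydroxyl are equivalent in the chalcone, so either oxygen gives the same ring C, and no protecting group is needed on ring A.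

Key step: step 7

The quinine- or quinidine-derived 9-epi thiourea, 1-[3,5-bis(trifluoromethyl)phenyl]-3-(6'-methoxycinchonan-9-yl)thiourea, is chosen to deliver the phenoxide to the Si face of C2 (S product); one calibration run settles which pseudo-enantiomer is used.

**Step 1**
Reactants: 1 phloroglucinol
Product: 2 1,3,5-tris(methoxymethoxy)benzene
Conditions: MOMCl, DIPEA, DMF, 0 °C → rt
Reagents that add atoms: chloromethyl methyl ether, COCCl
Why: Threefold Williamson-type O-alkylation of the phenols by the reactive α-chloro ether; the hindered amine base in DMF favours O- over C-alkylation.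

**Step 2**
Reactants: 2 1,3,5-tris(methoxymethoxy)benzene
Product: 3 1,3,5-tris(methoxymethoxy)-2-(3-methylbut-2-en-1-yl)benzene
Conditions: n-BuLi, TMEDA, THF, 0 °C; then prenyl bromide, −78 °C → rt
Reagents that add atoms: prenyl bromide (1-bromo-3-methylbut-2-ene), CC(C)=CCBr
Why: Directed ortho-metalation, since every ring hydrogen of 2 lies between two MOM ethers, followed by SN2 alkylation of the aryllithium at the primary allylic carbon.

**Step 3**
Reactants: 3 1,3,5-tris(methoxymethoxy)-2-(3-methylbut-2-en-1-yl)benzene
Product: 4 1,3,5-tris(methoxymethoxy)-2,4-bis(3-methylbut-2-en-1-yl)benzene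
Conditions: n-BuLi, TMEDA, THF, 0 °C; then prenyl bromide, −78 °C → rt
Reagents that add atoms: prenyl bromide (1-bromo-3-methylbut-2-ene), CC(C)=CCBr
Why: Second directed ortho-metalation at one of the two equivalent positions still flanked by two MOM ethers, then the same SN2 prenylation; the position left over is the future C4a.

**Step 4**
Reactants: 4 1,3,5-tris(methoxymethoxy)-2,4-bis(3-methylbut-2-en-1-yl)benzene
Product: 5 2,4-bis(3-methylbut-2-en-1-yl)benzene-1,3,5-triol
Conditions: HCl (0.5 M in MeOH), rt, argon
Reagents that add atoms: none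
Why: Acid-catalysed acetal methanolysis of the three aryl MOM ethers, which is fast on this electron-rich ring at room temperature, so the prenyl double bonds should survive the short exposure.

**Step 5**
Reactants: 6 caffeic acid
Product: 8 (E)-3-[3,4-bis(tert-butyldimethylsilyloxy)phenyl]acrylic acid, via tris-TBS silyl ester 7 (not isolated)
Conditions: TBSCl, imidazole, DMF, rt; then AcOH/THF/H2O, rt
Reagents that add atoms: tert-butyldimethylsilyl chloride, CC(C)(C)[Si](C)(C)Cl
Why: Silylation of the catechol and the acid, then selective hydrolysis of the labile silyl ester by aqueous acetic acid, which leaves the aryl silyl ethers intact.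

**Step 6**
Reactants: 5 2,4-bis(3-methylbut-2-en-1-yl)benzene-1,3,5-triol, 8 (E)-3-[3,4-bis(tert-butyldimethylsilyloxy)phenyl]acrylic acid
Product: 9 3,5-dihydroxy-2,4-bis(3-methylbut-2-en-1-yl)phenyl (E)-3-[3,4-bis(tert-butyldimethylsilyloxy)phenyl]acrylate
Conditions: DCC, DMAP (cat.), CH2Cl2, 0 °C; 8 added slowly to 5 (2 equiv)
Reagents that add atoms: none
Why: Steglich esterification; the two equivalent hydroxyls at C1 and C5 of 5 are less hindered than the C3 hydroxyl between the prenyl groups, and the excess of 5 suppresses diacylation.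

**Step 7**
Reactants: 9 3,5-dihydroxy-2,4-bis(3-methylbut-2-en-1-yl)phenyl (E)-3-[3,4-bis(tert-butyldimethylsilyloxy)phenyl]acrylate
Product: 11 (2S)-2-[3,4-bis(tert-butyldimethylsilyloxy)phenyl]-5,7-dihydroxy-6,8-bis(3-methylbut-2-en-1-yl)chroman-4-one, via chalcone 10 (not isolated)
Conditions: hν (300 nm, Pyrex), degassed PhMe (5 mM), 10 °C; then dark, concentrate to 0.1 M, quinine- or quinidine-derived thiourea (10 mol%, the pseudo-enantiomer that delivers (2S)-11), −20 °C
Reagents that add atoms: none
Why: Excitation of the aryl cinnamate homolyses the ArO–C(=O) bond and the caged acyl/aryloxyl radical pair recombines at C4a, the only ring A carbon that can re-aromatise, so this photo-Fries rearrangement (closest known type: hydroxyphenyl cinnamates to 2'-hydroxychalcones) forms C4–C4a without acid and spares the prenyl groups. Chalcone 10 is expected to be shielded from further photochemistry by excited-state proton transfer in its O–H···O=C chelate and to cyclise only slowly in cold, neutral toluene, so ring C closes once the bifunctional thiourea is added (closest known type: cinchona-thiourea-catalysed cyclisation of 2'-hydroxychalcones). Ring C closes by 6-endo-trig oxa-Michael addition of a phenoxide, ion-paired with the protonated quinuclidine, to the enone held by the thiourea, which forms O1–C2. C2 is the only new stereocentre and is set by the catalyst, which directs the oxygen to the Si face of C2 to give the S configuration. The step needs regioselectivity in both bond formations, and the substrate secures it: C4a is the only free ring carbon, and the two hydroxyls flanking the acyl group in 10 are related by the mirror plane through C4a and C7, so either closure gives the same flavanone. Low temperature and the hydrogen bond from the 5-hydroxyl to C4=O should disfavour retro-Michael opening, which would erode the configuration.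

**Step 8**
Reactants: 11 (2S)-2-[3,4-bis(tert-butyldimethylsilyloxy)phenyl]-5,7-dihydroxy-6,8-bis(3-methylbut-2-en-1-yl)chroman-4-one
Product: 12 6,8-diprenyleriodictyol, (2S)-2-(3,4-dihydroxyphenyl)-5,7-dihydroxy-6,8-bis(3-methylbut-2-en-1-yl)chroman-4-one
Conditions: Et3N·3HF, THF, 0 °C → rt
Reagents that add atoms: none
Why: Fluoride cleaves the two aryl silyl ethers in a buffered, weakly acidic medium that avoids base-induced opening of ring C, so C2 keeps its configuration and the prenyl groups are untouched.

**Compound list**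

1 | phloroglucinol (benzene-1,3,5-triol) | Oc1cc(O)cc(O)c1 | starting material
2 | 1,3,5-tris(methoxymethoxy)benzene | COCOc1cc(OCOC)cc(OCOC)c1 | intermediate
3 | 1,3,5-tris(methoxymethoxy)-2-(3-methylbut-2-en-1-yl)benzene | COCOc1cc(OCOC)c(CC=C(C)C)c(OCOC)c1 | intermediate
4 | 1,3,5-tris(methoxymethoxy)-2,4-bis(3-methylbut-2-en-1-yl)benzene | COCOc1cc(OCOC)c(CC=C(C)C)c(OCOC)c1CC=C(C)C | intermediate
5 | 2,4-bis(3-methylbut-2-en-1-yl)benzene-1,3,5-triol | CC(C)=CCc1c(O)cc(O)c(CC=C(C)C)c1O | intermediate
6 | caffeic acid, (E)-3-(3,4-dihydroxyphenyl)acrylic acid | OC(=O)/C=C/c1ccc(O)c(O)c1 | starting material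
7 | tert-butyldimethylsilyl (E)-3-[3,4-bis(tert-butyldimethylsilyloxy)phenyl]acrylate (formed in the flask, not isolated) | CC(C)(C)[Si](C)(C)OC(=O)/C=C/c1ccc(O[Si](C)(C)C(C)(C)C)c(O[Si](C)(C)C(C)(C)C)c1 | intermediate
8 | (E)-3-[3,4-bis(tert-butyldimethylsilyloxy)phenyl]acrylic acid | OC(=O)/C=C/c1ccc(O[Si](C)(C)C(C)(C)C)c(O[Si](C)(C)C(C)(C)C)c1 | intermediate
9 | 3,5-dihydroxy-2,4-bis(3-methylbut-2-en-1-yl)phenyl (E)-3-[3,4-bis(tert-butyldimethylsilyloxy)phenyl]acrylate | CC(C)=CCc1c(O)c(CC=C(C)C)c(O)cc1OC(=O)/C=C/c1ccc(O[Si](C)(C)C(C)(C)C)c(O[Si](C)(C)C(C)(C)C)c1 | intermediate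
10 | (E)-3-[3,4-bis(tert-butyldimethylsilyloxy)phenyl]-1-[2,4,6-trihydroxy-3,5-bis(3-methylbut-2-en-1-yl)phenyl]prop-2-en-1-one (chalcone, formed in the flask, not isolated) | CC(C)=CCc1c(O)c(CC=C(C)C)c(O)c(C(=O)/C=C/c2ccc(O[Si](C)(C)C(C)(C)C)c(O[Si](C)(C)C(C)(C)C)c2)c1O | intermediate
11 | (2S)-2-[3,4-bis(tert-butyldimethylsilyloxy)phenyl]-5,7-dihydroxy-6,8-bis(3-methylbut-2-en-1-yl)chroman-4-one | CC(C)=CCc1c(O)c(CC=C(C)C)c2c(c1O)C(=O)C[C@@H](c1ccc(O[Si](C)(C)C(C)(C)C)c(O[Si](C)(C)C(C)(C)C)c1)O2 | intermediate
12 | 6,8-diprenyleriodictyol, (2S)-2-(3,4-dihydroxyphenyl)-5,7-dihydroxy-6,8-bis(3-methylbut-2-en-1-yl)chroman-4-one | CC(C)=CCc1c(O)c(CC=C(C)C)c2c(c1O)C(=O)C[C@@H](c1ccc(O)c(O)c1)O2 | target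

Total step count: 8. Longest linear sequence: 7 steps (1, 2, 3, 4, 6, 7, 8).

**Steps most likely to fail**

Step 7. The photochemical acyl shift may lose to E/Z isomerisation of the cinnamate and to escape of the radical pair from the solvent cage. Ring closure that happens during irradiation, or outside the catalyst's control, would also lower the facial selectivity at C2. The fallback separates ring closure from enantiocontrol by a kinetic resolution. It sets out from 9: the irradiated solution (chalcone 10) is closed without chiral catalyst (NaOAc, EtOH, 60 °C) to the racemic flavanone F1. Asymmetric transfer hydrogenation (RuCl[(R,R)-TsDPEN](p-cymene), HCO2H/Et3N, EtOAc, rt), stopped near half conversion, should reduce the (2R) enantiomer to the cis-(2R,4R)-flavan-4-ol F2. The unreacted (2S) ketone, separated by chromatography, comes back to the route at 11. If the acyl shift itself is the weak point, the fallback given for step 6 avoids the photochemistry altogether.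

Step 6. Statistical over-acylation and acyl scrambling among the three hydroxyls may deplete the mono-ester. The fallback forms C4–C4a by directed metalation instead of through an ester; it sets out from 4 and 8. Acid 8 is converted (MeNHOMe·HCl, DCC, Et3N, CH2Cl2) into the Weinreb amide F3. Compound 4 is lithiated at its last free ring position (n-BuLi, THF, 0 °C) and acylated with F3 to give the tris-MOM chalcone F4. MgBr2·OEt2 (Et2O, rt) removes, with chelation assistance, one of the two equivalent MOM groups beside the carbonyl to give the 2'-hydroxychalcone F5, which cannot cyclise at its other, still protected ortho oxygen. The appropriate pseudo-enantiomer of the thiourea of step 7 (PhMe, −20 °C) closes it to the bis-MOM flavanone F6. HCl in MeOH (40 °C) then removes the two MOM and the two silyl groups, and the sequence comes back at 12.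

Step 4. The acid needed to cleave three MOM ethers may add the freed phenols across the neighbouring prenyl double bonds (chroman formation) or hydrate them. The fallback dispenses with protecting groups on ring A. It sets out from 1: direct twofold C-prenylation of phloroglucinol (prenyl bromide, aq. KOH, 0 °C), with chromatographic removal of mono- and triprenylated material, comes back at 5 and makes no new compound (F0).

**Further compounds**

F1 | step 7 | racemic 2-[3,4-bis(tert-butyldimethylsilyloxy)phenyl]-5,7-dihydroxy-6,8-bis(3-methylbut-2-en-1-yl)chroman-4-one | CC(C)=CCc1c(O)c(CC=C(C)C)c2c(c1O)C(=O)CC(c1ccc(O[Si](C)(C)C(C)(C)C)c(O[Si](C)(C)C(C)(C)C)c1)O2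
F2 | step 7 | (2R,4R)-2-[3,4-bis(tert-butyldimethylsilyloxy)phenyl]-6,8-bis(3-methylbut-2-en-1-yl)chromane-4,5,7-triol | CC(C)=CCc1c(O)c(CC=C(C)C)c2c(c1O)[C@H](O)C[C@H](c1ccc(O[Si](C)(C)C(C)(C)C)c(O[Si](C)(C)C(C)(C)C)c1)O2
F3 | step 6 | (E)-3-[3,4-bis(tert-butyldimethylsilyloxy)phenyl]-N-methoxy-N-methylacrylamide | CON(C)C(=O)/C=C/c1ccc(O[Si](C)(C)C(C)(C)C)c(O[Si](C)(C)C(C)(C)C)c1
F4 | step 6 | (E)-3-[3,4-bis(tert-butyldimethylsilyloxy)phenyl]-1-[2,4,6-tris(methoxymethoxy)-3,5-bis(3-methylbut-2-en-1-yl)phenyl]prop-2-en-1-one | COCOc1c(CC=C(C)C)c(OCOC)c(CC=C(C)C)c(OCOC)c1C(=O)/C=C/c1ccc(O[Si](C)(C)C(C)(C)C)c(O[Si](C)(C)C(C)(C)C)c1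
F5 | step 6 | (E)-3-[3,4-bis(tert-butyldimethylsilyloxy)phenyl]-1-[2-hydroxy-4,6-bis(methoxymethoxy)-3,5-bis(3-methylbut-2-en-1-yl)phenyl]prop-2-en-1-one | COCOc1c(CC=C(C)C)c(OCOC)c(CC=C(C)C)c(O)c1C(=O)/C=C/c1ccc(O[Si](C)(C)C(C)(C)C)c(O[Si](C)(C)C(C)(C)C)c1
F6 | step 6 | (2S)-2-[3,4-bis(tert-butyldimethylsilyloxy)phenyl]-5,7-bis(methoxymethoxy)-6,8-bis(3-methylbut-2-en-1-yl)chroman-4-one | COCOc1c(CC=C(C)C)c(OCOC)c(CC=C(C)C)c2c1C(=O)C[C@@H](c1ccc(O[Si](C)(C)C(C)(C)C)c(O[Si](C)(C)C(C)(C)C)c1)O2
F0 | step 4 | none | none
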